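## Retrosynthetic overview

1. No ring is built. Ring B is bought as (E)-4-propenylsyringol 1 and converted to its vinyl ether 2; ring A is bought as syringaldehyde 3 and masked as pivalate 4.
2. Key disconnection C7–C8 (C7 = carbinol carbon, C8 = aryloxy-bearing carbon): the acyl-anion equivalent of 4 (Breslow enaminol 5) adds in Markovnikov fashion to 2 under a chiral triazolylidene, giving (S)-α-aryloxy ketone 6 and setting C8.
3. C7–H: chelation-controlled hydride addition to 6 gives erythro alcohol 7 (C7 R), and the same hydride removes the pivalate to give target 8.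

Assumption: 1 is used as the pure E isomer (commercial flavour-grade material, E-enriched by recrystallisation if the lot contains Z).

## Route

Step 1
Reactants: 1 (E)-2,6-dimethoxy-4-(prop-1-enyl)phenol
Product: 2 (E)-1,3-dimethoxy-5-(prop-1-enyl)-2-(vinyloxy)benzene
Conditions: vinyl acetate (3 equiv), [IrCl(C8H12)]2 (1 mol%), Na2CO3 (0.6 equiv), toluene, 100 °C
Reagents that add atoms: vinyl acetate, CC(=O)OC=C
Why: Iridium-catalysed transfer vinylation (phenol O–H addition to vinyl acetate, then β-acetate elimination) gives aryl vinyl ethers under weakly basic conditions that leave the conjugated (E)-propenyl group alone; no stereocentre is formed.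

Step 2
Reactants: 3 syringaldehyde (4-hydroxy-3,5-dimethoxybenzaldehyde)
Product: 4 4-formyl-2,6-dimethoxyphenyl pivalate
Conditions: PivCl (1.2 equiv), Et3N (1.5 equiv), DMAP (5 mol%), CH2Cl2, 0 °C to rt
Reagents that add atoms: pivaloyl chloride, CC(C)(C)C(=O)Cl
Why: DMAP-catalysed O-acylation of the acidic phenol gives a bulky aryl ester that keeps the phenol from quenching the carbene, resists acyl transfer to the carbene in step 3 and is removed by hydride in step 4; no stereocentre is formed.

Step 3
Reactants: 2 (E)-1,3-dimethoxy-5-(prop-1-enyl)-2-(vinyloxy)benzene (1.5 equiv); 4 4-formyl-2,6-dimethoxyphenyl pivalate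
Product: 6 4-[(2S)-2-{2,6-dimethoxy-4-[(E)-prop-1-enyl]phenoxy}propanoyl]-2,6-dimethoxyphenyl pivalate, via Breslow enaminol 5 (not isolated)
Conditions: (5aS,10bR)-2-(pentafluorophenyl)-5a,10b-dihydro-4H,6H-indeno[2,1-b][1,2,4]triazolo[4,3-d][1,4]oxazinium tetrafluoroborate (10 mol%), KO2CCMe3 (20 mol%), Me3CCO2H (10 mol%), toluene, 40 °C
Reagents that add atoms: none
Why: Proposed new method: enantioselective intermolecular Markovnikov hydroacylation of an aryl vinyl ether by a chiral triazolylidene, in which the carbene turns 4 into Breslow enaminol 5, the enol O–H (relayed by pivalic acid) protonates the nucleophilic CH2 terminus of 2 while the acyl-anion carbon bonds to the developing oxocarbenium carbon inside one hydrogen-bonded, ene-like assembly, the indane wall of the catalyst leaving the Re face of that carbon open so that C8 forms as (S) (sense of induction to be confirmed on the first run, the (5aR,10bS) antipode being equally available), after which the azolium alkoxide collapses to ketone 6 and releases the carbene; enol-ether polarity dictates the branched regiochemistry, the carboxylate buffer is too weakly basic to epimerise the α-aryloxy ketone, and the closest known reactions are carbene-catalysed hydroacylation of cyclopropenes and styrenes and the asymmetric aza-benzoin addition of Breslow intermediates to imines.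

Step 4
Reactants: 6 4-[(2S)-2-{2,6-dimethoxy-4-[(E)-prop-1-enyl]phenoxy}propanoyl]-2,6-dimethoxyphenyl pivalate
Product: 8 (1R,2S)-2-{2,6-dimethoxy-4-[(E)-prop-1-enyl]phenoxy}-1-(4-hydroxy-3,5-dimethoxyphenyl)propan-1-ol (target CNP0174373.1), via erythro alcohol pivalate 7 (not isolated)
Conditions: LiAlH4 (3 equiv), Et2O, −78 °C, then 0 °C; aq. KNaC4H4O6 work-up
Reagents that add atoms: none
Why: Cram-chelate 1,2-induction, in which Li+ bridges the carbonyl oxygen and the ether oxygen of the 2,6-dimethoxyphenoxy group (helped by its ortho methoxy groups) and hydride adds at −78 °C from the face carrying H-8 to set C7 as (R) (erythro, 7R,8S), after which the excess LiAlH4 reductively cleaves the aryl pivalate at 0 °C without touching the propenyl group or C8.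

## Compound list

1 | (E)-2,6-dimethoxy-4-(prop-1-enyl)phenol (4-propenylsyringol) | C/C=C/c1cc(OC)c(O)c(OC)c1 | starting material
2 | (E)-1,3-dimethoxy-5-(prop-1-enyl)-2-(vinyloxy)benzene | C/C=C/c1cc(OC)c(OC=C)c(OC)c1 | intermediate
3 | syringaldehyde (4-hydroxy-3,5-dimethoxybenzaldehyde) | COc1cc(C=O)cc(OC)c1O | starting material
4 | 4-formyl-2,6-dimethoxyphenyl pivalate | COc1cc(C=O)cc(OC)c1OC(=O)C(C)(C)C | intermediate
5 | Breslow enaminol: the former aldehyde carbon of 4 (bearing OH and the aryl group) double-bonded to C1 of the (5aS,10bR)-2-(pentafluorophenyl)-5a,10b-dihydro-4H,6H-indeno[2,1-b][1,2,4]triazolo[4,3-d][1,4]oxazine ring | OC(c1cc(OC)c(OC(=O)C(C)(C)C)c(OC)c1)=C1N(c2c(F)c(F)c(F)c(F)c2F)N=C2CO[C@H]3Cc4ccccc4[C@H]3N12 | intermediate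
6 | 4-[(2S)-2-{2,6-dimethoxy-4-[(E)-prop-1-enyl]phenoxy}propanoyl]-2,6-dimethoxyphenyl pivalate | C/C=C/c1cc(OC)c(O[C@@H](C)C(=O)c2cc(OC)c(OC(=O)C(C)(C)C)c(OC)c2)c(OC)c1 | intermediate
7 | 4-[(1R,2S)-2-{2,6-dimethoxy-4-[(E)-prop-1-enyl]phenoxy}-1-hydroxypropyl]-2,6-dimethoxyphenyl pivalate | C/C=C/c1cc(OC)c(O[C@@H](C)[C@H](O)c2cc(OC)c(OC(=O)C(C)(C)C)c(OC)c2)c(OC)c1 | intermediate
8 | (1R,2S)-2-{2,6-dimethoxy-4-[(E)-prop-1-enyl]phenoxy}-1-(4-hydroxy-3,5-dimethoxyphenyl)propan-1-ol | C/C=C/c1cc(OC)c(O[C@@H](C)[C@H](O)c2cc(OC)c(O)c(OC)c2)c(OC)c1 | target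

## Step count and risks

Total steps: 4. Longest linear sequence: 3 (1 → 2 → 6 → 8, or 3 → 4 → 6 → 8).

Steps most likely to fail, in order of risk: step 3, step 4, step 1.

**Step 3 (proposed new hydroacylation).** The risks are that reversible benzoin formation from 4 outruns the addition, that the vinyl ether is lost to acid-catalysed side reactions, or that ee is low or eroded at the enolisable ketone.

The fallback uses known chemistry only; it sets out from 1 and comes back to the route at 6. Phenol 1 is pivaloylated (PivCl, Et3N, DMAP, CH2Cl2) to 2,6-dimethoxy-4-[(E)-prop-1-enyl]phenyl pivalate F1. Shi epoxidation of F1 with the D-fructose-derived ketone (KHSO5 as 2KHSO5·KHSO4·K2SO4, K2CO3 buffer, MeCN/dimethoxymethane/water, 0 °C) gives 2,6-dimethoxy-4-[(2R,3R)-3-methyloxiran-2-yl]phenyl pivalate F2; here the asymmetric step is again organocatalytic and sets both centres. Oxidative epoxide opening with DMSO (cat. TfOH, then iPr2NEt) attacks only the benzylic carbon and gives 4-[(2R)-2-hydroxypropanoyl]-2,6-dimethoxyphenyl pivalate F3, with the C8–O bond untouched. Mitsunobu etherification of F3 with a second equivalent of 1 (PPh3, DIAD, toluene, 0 °C) inverts C8 and delivers (S)-ketone 6, which enters step 4 unchanged.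

**Step 4 (one-pot chelation-controlled reduction and ester cleavage).** The risks are a modest erythro:threo ratio with LiAlH4, or loss of the benzylic oxygen through a quinone methide once the phenoxide is free.

The fallback sets out from 6 and comes back at 8. It separates the two events and puts C7 under catalyst control instead of substrate control. Corey–Bakshi–Shibata reduction of 6 with (R)-2-methyl-CBS-oxazaborolidine (20 mol%) and catecholborane in toluene at −78 °C gives 7, now isolated; this assumes the aryl group acts as the large substituent, and the catalyst antipode is to be confirmed. NaOMe in MeOH at rt then removes the pivalate to give 8. No compound outside the list is made (F0).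

**Step 1 (transfer vinylation of a di-ortho-substituted phenol).** The risks are sluggish O-vinylation or competing O-acetylation.

The fallback sets out from 1 and comes back at 2. It replaces catalytic vinyl transfer by alkylation and elimination. O-alkylation of 1 with excess 1,2-dibromoethane (K2CO3, acetone, reflux) gives (E)-2-(2-bromoethoxy)-1,3-dimethoxy-5-(prop-1-enyl)benzene F4, and E2 elimination with KOC(CH3)3 in THF at 0 °C to rt gives 2.

## Further compounds

F1 | step 3 | 2,6-dimethoxy-4-[(E)-prop-1-enyl]phenyl pivalate | C/C=C/c1cc(OC)c(OC(=O)C(C)(C)C)c(OC)c1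
F2 | step 3 | 2,6-dimethoxy-4-[(2R,3R)-3-methyloxiran-2-yl]phenyl pivalate | C[C@H]1O[C@@H]1c1cc(OC)c(OC(=O)C(C)(C)C)c(OC)c1
F3 | step 3 | 4-[(2R)-2-hydroxypropanoyl]-2,6-dimethoxyphenyl pivalate | C[C@@H](O)C(=O)c1cc(OC)c(OC(=O)C(C)(C)C)c(OC)c1
F0 | step 4 | none | none
F4 | step 1 | (E)-2-(2-bromoethoxy)-1,3-dimethoxy-5-(prop-1-enyl)benzene | C/C=C/c1cc(OC)c(OCCBr)c(OC)c1
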